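**Assumption:** the target SMILES has no stereocentres and no E/Z-stereogenic double bonds, so nigrasin I is achiral and the "single enantiomer" requirement is met automatically; no step needs stereocontrol.

## Retrosynthetic overview

1. Nigrasin I ⇒ global deprotection of a 5,7-di-O-acetyl, 2',4'-di-O-MOM flavone whose C8 reverse-prenyl group comes from an aromatic Claisen rearrangement of a 7-O-prenyl ether.
2. The 3-prenylflavone core ⇒ one Rh(III)-catalysed oxidative [4+2] annulation of a salicylaldehyde (A ring; formyl C–H plus phenol O–H) with an aryl prenyl alkyne (B ring, C2, C3 and the C3-prenyl already attached). This bold step replaces the usual Baker–Venkataraman/diketone C-prenylation sequence.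
3. Alkyne ⇒ 2,4-dihydroxybenzaldehyde (MOM protection, Ohira–Bestmann, acetylide prenylation). Aldehyde ⇒ 2,4,6-trihydroxybenzaldehyde by 4-O-selective prenylation; its two ortho-OH groups are equivalent.
4. Ring order: rings A and B are bought intact; ring C (the pyranone) is the only ring formed (step 5); the C8 quaternary carbon is set afterwards (step 6).

## Route

**Step 1**
Reactants: 1, 2,4-dihydroxybenzaldehyde
Product: 3, 2,4-bis(methoxymethoxy)benzaldehyde
Conditions: MOMCl (3 equiv), i-Pr2NEt (4 equiv), CH2Cl2, 0 °C → reflux
Reagents that add atoms: 2, chloromethyl methyl ether (MOMCl), COCCl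
Why: Standard O-alkylation of both phenols as MOM acetals (excess reagent and heat force the H-bonded 2-OH); MOM survives the later base, organometallic and thermal steps.

**Step 2**
Reactants: 3, 2,4-bis(methoxymethoxy)benzaldehyde
Product: 5, 1-ethynyl-2,4-bis(methoxymethoxy)benzene
Conditions: Ohira–Bestmann reagent (1.3 equiv), K2CO3 (2 equiv), MeOH, rt
Reagents that add atoms: 4, dimethyl (1-diazo-2-oxopropyl)phosphonate, COP(=O)(OC)C(=[N+]=[N-])C(C)=O (supplies the terminal alkyne carbon)
Why: Seyferth–Gilbert homologation (Ohira–Bestmann modification) converts ArCHO into ArC≡CH under mild carbonate conditions that leave MOM ethers untouched.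

**Step 3**
Reactants: 5, 1-ethynyl-2,4-bis(methoxymethoxy)benzene
Product: 7, 1-(5-methylhex-4-en-1-yn-1-yl)-2,4-bis(methoxymethoxy)benzene (Ar–C≡C–CH2–CH=CMe2)
Conditions: EtMgBr (1.1 equiv), THF, 0 → 40 °C; then CuCl (10 mol %), prenyl bromide (1.2 equiv), THF, 45 °C
Reagents that add atoms: 6, 1-bromo-3-methylbut-2-ene (prenyl bromide), CC(C)=CCBr
Why: Cu(I)-catalysed allylation of an alkynyl Grignard (classical skipped-enyne synthesis); the copper acetylide attacks the unhindered primary carbon, giving the linear prenyl product, and any minor SN2′ isomer is separable.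

**Step 4**
Reactants: 8, 2,4,6-trihydroxybenzaldehyde
Product: 10, 2,6-dihydroxy-4-[(3-methylbut-2-en-1-yl)oxy]benzaldehyde
Conditions: prenol (1.05 equiv), PPh3 (1.1 equiv), DIAD (1.1 equiv), THF, 0 °C → rt
Reagents that add atoms: 9, 3-methylbut-2-en-1-ol (prenol), CC(C)=CCO
Why: Mitsunobu etherification; the 4-OH (para to CHO) is the most acidic phenol and the only one not H-bonded to the formyl group, so it is alkylated selectively, and the neutral conditions avoid C-prenylation of the phloroglucinol ring.

**Step 5 (key step)**
Reactants: 10, 2,6-dihydroxy-4-(prenyloxy)benzaldehyde (1.0 equiv); 7, aryl prenyl alkyne (1.2 equiv)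
Product: 11, 2-[2,4-bis(methoxymethoxy)phenyl]-5-hydroxy-3-(3-methylbut-2-en-1-yl)-7-[(3-methylbut-2-en-1-yl)oxy]-4H-chromen-4-one
Conditions: [RhCl(cod)]2 (2 mol %), 1,2,3,4-tetraphenylcyclopentadiene (8 mol %), Cu(OAc)2·H2O (2.2 equiv), o-xylene, 120 °C, N2; EDTA/NH4Cl work-up to release Cu from the 5-hydroxy-4-keto chelate
Reagents that add atoms: none (both fragments are listed reactants; Cu(II) only removes 2 H)
Why: Rh(III)-catalysed oxidative formyl C–H/phenol O–H annulation of salicylaldehydes with internal alkynes (a known chromone synthesis, here untested on a skipped enyne). Phenoxide-directed C–H rhodation gives an acyl-rhodacycle, and the alkyne inserts with its aryl-bearing carbon on Rh, so C–O reductive elimination places the aryl at C2 and the prenyl-bearing carbon at C3. The two ortho-OH groups of 10 are equivalent, so there is no A-ring regiochemistry issue; the unused one becomes the 5-OH.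

**Step 6**
Reactants: 11, 7-O-prenyl-3-prenylflavone
Product: 13, 2-[2,4-bis(methoxymethoxy)phenyl]-8-(2-methylbut-3-en-2-yl)-3-(3-methylbut-2-en-1-yl)-4-oxo-4H-chromene-5,7-diyl diacetate (any 7-monoacetate is carried forward; both converge in step 7)
Conditions: Ac2O (10 equiv), N,N-diethylaniline, 185 °C, sealed tube, Ar, 3 h
Reagents that add atoms: 12, acetic anhydride, CC(=O)OC(C)=O
Why: Aromatic Claisen [3,3] rearrangement of the 7-O-prenyl ether delivers the tertiary terminus to C8. C8 is favoured electronically (C7–C8 bond fixation, as for 7-allyloxychromones and coumarins) and sterically (C6 is flanked by the 5-O substituent). In situ acetylation of the freed 7-OH (anhydride-trapping variant) prevents abnormal Claisen rearrangement and dihydrofuran formation; the new quaternary carbon carries two methyls and is not stereogenic.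

**Step 7**
Reactants: 13, diacetate bis-MOM flavone
Product: 14, nigrasin I, 2-(2,4-dihydroxyphenyl)-5,7-dihydroxy-8-(2-methylbut-3-en-2-yl)-3-(3-methylbut-2-en-1-yl)-4H-chromen-4-one
Conditions: K2CO3, MeOH, rt, 30 min; then 3 M aq. HCl added (MeOH/H2O), 40 °C, one pot
Reagents that add atoms: none
Why: Base methanolysis of the aryl acetates followed by acid-catalysed acetal (MOM) methanolysis; this mild acid is the standard MOM removal for prenylated flavonoids and is too weak to protonate the monosubstituted vinyl group (dihydrofuran formation) or cyclise the prenyl group.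

## Compound list

1 | 2,4-dihydroxybenzaldehyde | O=Cc1ccc(O)cc1O | starting material
2 | chloromethyl methyl ether (MOMCl) | COCCl | starting material (reagent)
3 | 2,4-bis(methoxymethoxy)benzaldehyde | COCOc1ccc(C=O)c(OCOC)c1 | intermediate
4 | dimethyl (1-diazo-2-oxopropyl)phosphonate | COP(=O)(OC)C(=[N+]=[N-])C(C)=O | starting material (reagent)
5 | 1-ethynyl-2,4-bis(methoxymethoxy)benzene | C#Cc1ccc(OCOC)cc1OCOC | intermediate
6 | 1-bromo-3-methylbut-2-ene (prenyl bromide) | CC(C)=CCBr | starting material
7 | 1-(5-methylhex-4-en-1-yn-1-yl)-2,4-bis(methoxymethoxy)benzene | CC(C)=CCC#Cc1ccc(OCOC)cc1OCOC | intermediate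
8 | 2,4,6-trihydroxybenzaldehyde | O=Cc1c(O)cc(O)cc1O | starting material
9 | 3-methylbut-2-en-1-ol (prenol) | CC(C)=CCO | starting material
10 | 2,6-dihydroxy-4-[(3-methylbut-2-en-1-yl)oxy]benzaldehyde | CC(C)=CCOc1cc(O)c(C=O)c(O)c1 | intermediate
11 | 2-[2,4-bis(methoxymethoxy)phenyl]-5-hydroxy-3-prenyl-7-(prenyloxy)-4H-chromen-4-one | CC(C)=CCOc1cc(O)c2c(=O)c(CC=C(C)C)c(-c3ccc(OCOC)cc3OCOC)oc2c1 | intermediate
12 | acetic anhydride | CC(=O)OC(C)=O | starting material (reagent)
13 | 2-[2,4-bis(methoxymethoxy)phenyl]-8-(2-methylbut-3-en-2-yl)-3-prenyl-4-oxo-4H-chromene-5,7-diyl diacetate | C=CC(C)(C)c1c(OC(C)=O)cc(OC(C)=O)c2c(=O)c(CC=C(C)C)c(-c3ccc(OCOC)cc3OCOC)oc12 | intermediate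
14 | nigrasin I | C=CC(C)(C)c1c(O)cc(O)c2c(=O)c(CC=C(C)C)c(-c3ccc(O)cc3O)oc12 | target

## Summary

**Total steps:** 7
**Longest linear sequence:** 6 (steps 1 → 2 → 3 → 5 → 6 → 7, from 2,4-dihydroxybenzaldehyde)

**Steps most likely to fail, with fallbacks:**

1. **Step 5 (Rh annulation).** Risks are skipped-enyne isomerisation, decarbonylation to a benzofuran, and premature reaction of the prenyl ether at 120 °C. Fallback: drop the C–H annulation. Add the lithium acetylide of 5 to an O-protected A-ring aldehyde, oxidise to the ynone, 6-endo iodocyclise (ICl) to the 3-iodoflavone, and install the prenyl by Stille coupling with tributyl(prenyl)stannane.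

2. **Step 6 (Claisen).** Risks are C6 versus C8 regioselectivity and secondary rearrangement of the 1,1-dimethylallyl phenol. Fallback: set the reverse prenyl before ring C is built. Claisen rearrangement of the symmetric aldehyde 10 can give only one C-reverse-prenyl isomer (both ortho carbons equivalent, para position blocked by CHO). Then MOM-protect the less hindered 4- and 6-OH groups and run the annulation through the remaining hindered 2-OH, which fixes the substituent at C8; C3-prenyl and ring C still come from alkyne 7.

3. **Step 4 (selective mono-O-prenylation of a triol).** Risks are bis-alkylation and poor conversion. Fallback: make the aldehyde by directed ortho-metalation instead. O-prenylate 3,5-bis(methoxymethoxy)phenol, lithiate between the two OMOM groups (n-BuLi) and formylate with DMF, then remove the ortho-MOM groups under mild acid to reach 10 without any selectivity requirement.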